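Slowness is the whole question here: at 10.0 h the winter run still holds 36.1% electrophile against 14.3% target, so you want to know how far the reaction gets while the dose comes in.

| flask | electrophile | nucleophile | solid base | remark | time |
|---|---|---|---|---|---|
| winter | 0.13 M (fed, over 20 h) | 0.19 M | 0.195 M | run made earlier; the fed solution adds 0.20 times the starting volume |  |
| spring | 0.13 M (fed, over 20 h) | 0.29 M | 0.195 M | run made earlier; the fed solution adds 0.20 times the starting volume |  |
| ash | 0.13 M (fed, over 20 h) | 0.140 M | 0.195 M | the fed solution adds 0.20 times the starting volume | 20 h |
| maple | 0.13 M (fed, over 20 h) | 0.210 M | 0.195 M | the fed solution adds 0.20 times the starting volume | 20 h |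

| run | time / h | electrophile / % | target / % |
|---|---|---|---|
| winter | 1.33 | 6.0 | 0 |
| winter | 3.00 | 12.7 | 1.5 |
| winter | 4.00 | 17.4 | 2.4 |
| winter | 6.00 | 24.2 | 6.3 |
| winter | 8.00 | 29.8 | 10.6 |
| winter | 10.0 | 36.1 | 14.3 |
| spring | 0.833 | 3.9 | 0.7 |
| spring | 1.33 | 5.5 | 0.5 |
| spring | 2.00 | 9.1 | 0.9 |
| spring | 3.00 | 12.2 | 1.7 |
| spring | 4.00 | 16.6 | 3.1 |
| spring | 6.00 | 21.8 | 8.4 |
| spring | 10.0 | 31.5 | 18.6 |

(scatter of a reading: 0.5 percentage points)

- every charge counts on the volume at the start, and the solution that is fed holds the whole dose
- solid, in amounts per volume of the solution: solid base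
- what was read earlier has a scatter of 0.5 percentage points, one standard deviation
- at the start none of the solid base is in solution
- percentages count the whole charge, also what has not yet gone in

- part of the electrophile that has reacted at the end, ash
- part of the electrophile that has reacted at the end, maple
- what raising the concentration of nucleophile from its lowest to its highest value here does to the part of the electrophile that has reacted (changes below 5 percentage points count as none) (it falls / no change / it rises)

Divide the rise in target from 6.00 h to 10.0 h by the mean electrophile in that window. Winter gives 0.0663 h⁻¹, spring 0.0957 h⁻¹. In logarithms, the ratio of these against the ratio of nucleophile charges reads as an order of 0.866. With a scatter of 0.5 percentage points per reading, I take first order. But the flask has grown by a factor 1.08 by mid-window and has lost nucleophile, which I count one for one with target. Correcting both runs and averaging gives the second-order constant k = 0.00654 M⁻¹ min⁻¹. The electrophile's half-life is then T = ln 2/(k[nucleophile]).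

A steady feed against first-order loss leaves a reacted share X = 1 − (1 − e^−x)/x, where x = ln 2 times dosing time over T. With ash's charged nucleophile, T = 12.6 h and X = 39.3%. Objection: that is too rich, since the feed dilutes and the nucleophile gets used. Using the end-of-run nucleophile throughout, T = 23.8 h and X = 24.2%. Objection: that is too lean, since the early flask is richer. I commit to the midpoint, 31.7%. For maple the same two bounds, 51.0% and 35.2%, give 43.1%, so the part reacted rises.

The forecast says 29% and 40%, and it rises: “I take values between the two.” Its numbers lie a little below mine .

The flask gives 29.1% for ash and 40.0% for maple, and it rises, by 11 points, so the forecast holds. In ash at 20.0 h, free nucleophile stands at 46.1% of its charge. Put that into k and T is 32.9 h, beside 29 h from the true constant.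

    electrophile + nucleophile → acid set free + target (k = 0.00740 M⁻¹ min⁻¹)
    acid set free + free base ⇌ salt of the base (K = 17.0 M⁻¹, k = 0.0140 M⁻¹ min⁻¹)
    nucleophile + acid set free ⇌ protonated nucleophile, settled at all times (K = 6800 M⁻¹)
    solid base ⇌ free base, rate k4*(cs4 - [free base]) while solid is left; crystals form when [free base] > cs4 (solubility = 0.0630 M, k = 1.80 × 10⁻⁴ min⁻¹)

Ash left until 2.0 d holds 51.2% electrophile, and its free nucleophile falls from 9.98% of the charge then to 4.01% at 3.0 d. With the mean of those two, T = 216 h, so 24.0 h later the electrophile should stand at 47.4%. The flask read at 3.0 d holds 47.3%.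

Readings and results are simulated with made-up constants; scatter was added.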